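The readings are calculated with constants of no real substance; scatter was added.

Birch, an earlier run of this catalysed conversion of substrate into target, holds twice the catalyst of ash and loses substrate at 0.00326 /h against 0.00163 /h, which is twice as fast, though it holds less other conformer. So I read the loss as pseudo-first-order in substrate, its rate constant in proportion to catalyst.

| flask | substrate | other conformer | catalyst | temperature | remark | time |
|---|---|---|---|---|---|---|
| ash | 1 M | 0.25 M | 25 mM | 45 °C | run made earlier |  |
| maple | 1 M | 0.25 M | 100 mM | 70 °C | run made earlier |  |
| birch | 1 M | 0.12 M | 50 mM | 45 °C | run made earlier |  |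
| Thursday's | 1.0 M | 0.250 M | 50 mM | 50 °C |  | 30 h |
| Saturday's | 1.0 M | 0.250 M | 50 mM | 90 °C |  | 30 h |
| Friday's | 1.0 M | 0.250 M | 50 mM | 70 °C |  | 30 h |

- ash (time / h: target / %, substrate / %): 1.50: 0.1, 79.6; 5.00: 0.7, 79.5; 8.00: 0.4, 79.6; 12.0: 1.2, 78.5; 20.0: 2.2, 77.3; 25.0: 2.9, 76.6
- maple (time / h: target / %, substrate / %): 0.667: 3.4, 77.3; 1.00: 4.4, 76.0; 2.00: 9.0, 71.6; 3.00: 12.4, 67.8; 6.00: 20.8, 57.0; 10.0: 28.9, 45.1
- birch (time / h: target / %, substrate / %): 2.00: 0.4, 88.5; 4.00: 1.0, 88.2; 6.00: 1.7, 87.7; 12.0: 3.3, 85.8; 25.0: 7.1, 82.1

(readings scatter by 0.3 percentage points)

- the analysis behind the earlier runs scatters by 0.3 percentage points, standard deviation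
- in a conversion other conformer counts as not yet reacted

- the flask with the highest amount of target, in percent of the substrate and other conformer together charged ("all alike" if they lie within 1.5 percentage points) (Thursday's / Saturday's / Friday's / all alike)
- final target, as a percentage of the substrate and other conformer together charged, in Thursday's
- final target, as a percentage of the substrate and other conformer together charged, in Saturday's
- final target, as a percentage of the substrate and other conformer together charged, in Friday's

At a given temperature, catalyst times time is then the clock, and Thursday's, Friday's and Saturday's share one value of it, 90.0 M·min. I call this the catalyst dose.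

Now the ladder, per unit of dose, as I read it. At maple's temperature substrate goes with 0.577 /M/h, much faster than the 0.0653 /M/h at birch's. Next comes target: in maple, substrate plus target sinks from 80.2 % to 74.0 % between its fourth and sixth readings. I read that as target's onward loss and assume it runs on catalyst too, which gives 0.429 /M/h, slower than substrate's loss at that temperature. In ash, other conformer adds nothing I can read to this ladder: substrate plus target ends at 79.5 %, close to substrate's share of the charge, 80.0 %.

With these two constants, two first-order steps in a row put target's peak at a dose of 120 M·min. Friday's, at maple's temperature, stops before that, and I reckon 32.6 % of target. Birch's constant, from a flask colder than Thursday's, gives 7.46 % for Thursday's, which I take as a low estimate. Saturday's is hotter than Friday's, so I expect the same dose to carry Saturday's past its peak, and I commit to Friday's.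

The forecast also names Friday's: 11.7 % (10 % to 13.5 %) for Thursday's, above my low estimate, 30 % (25 % to 36 %) for Friday's, a little under my figure, and 6 % (1 % to 16 %) for Saturday's, where “target mostly burns off”.

The flasks give 10.6 % in Thursday's, 33.5 % in Friday's and 16.3 % in Saturday's, so Friday's leads.

    substrate ⇌ other conformer (K = 0.0200, k = 0.0220 /h, Ea = 121 kJ/mol, ΔH = −66.0 kJ/mol)
    catalyst + other conformer → catalyst + isomer of the product (k = 14.0 /M/h, Ea = 59.0 kJ/mol)
    substrate + target → side product (k = 0.00330 /M/h, Ea = 91.0 kJ/mol)
    2 other conformer → homo dimer (k = 0.670 /M/h, Ea = 79.0 kJ/mol)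
    substrate + catalyst → catalyst + target (k = 2.70 /M/h, Ea = 80.0 kJ/mol)
    catalyst + target → catalyst + over-reaction product (k = 1.50 /M/h, Ea = 71.0 kJ/mol)
    (constants at 90 °C)

Saturday's loses its target to the over-reaction product: with that step struck out, target ends at 82.5 % instead of 16.3 %. Saturday's dose is 3.06 times the dose of the peak that the scheme's two catalysed constants give at Saturday's temperature, so it lies beyond that peak. The two-step reckoning then gives 15.8 %. A neighbour of Saturday's with 0.085 M of catalyst takes a dose of 153 M·min, for which the same reckoning gives 3.74 %, and that flask holds 3.78 %.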